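- A small charge of impurity, 0.32 mM, stands in this flask against 0.65 mM of free catalyst, about half as much. Read as a catalyst poison, it removes its own amount and leaves a working catalyst of 0.330 mM.

| flask | starting material | free catalyst | impurity | remark | time |
|---|---|---|---|---|---|
| teal | 0.013 M | 0.91 mM | 0.32 mM | run made earlier |  |
| blue | 0.013 M | 1.4 mM | 0.32 mM | run made earlier |  |
| violet | 0.013 M | 0.65 mM | 0.16 mM | run made earlier |  |
| flask | 0.013 M | 0.65 mM | 0.32 mM |  | 1.5 h |

| run | time / min | target / % | side product / % |
|---|---|---|---|
| teal | 4.00 | 2.8 | 1.7 |
| teal | 10.0 | 4.9 | 1.7 |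
| teal | 25.0 | 11.4 | 11.8 |
| teal | 50.0 | 17.5 | 27.7 |
| blue | 15.0 | 14.9 | 5.1 |
| blue | 25.0 | 20.3 | 16.6 |
| blue | 40.0 | 29.5 | 27.7 |
| blue | 50.0 | 32.0 | 35.4 |
| violet | 6.00 | 1.8 | 0 |
| violet | 20.0 | 7.8 | 6.9 |
| violet | 40.0 | 10.5 | 17.9 |
| violet | 50.0 | 14.9 | 24.0 |

(each reading ± 1 percentage point)

- percent here means starting material units held: one side product counts as two

1. concentration of target at 1.5 h, in M
2. concentration of side product at 1.5 h, in M

- The readings of teal and blue favour that subtraction. At 50.0 min, the logarithm of the fraction of starting material left in blue is 1.86 times teal's, while the working catalyst stands at 1.83 times and the charged catalyst at 1.54 times.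
- At 1.5 h this flask reaches 29.7 mM·min of catalyst dose, the working catalyst multiplied by time. Teal at its last reading had 29.5 mM·min, so the two doses match.
- Reading each side product as one starting material plus one target, and so counting it once instead of twice, teal had made 31.3 % of target in all. The reckoning here therefore commits to [target] + [side product] of about 0.00410 M and leaves the split open.
- The forecast says 0.0029 M of target and 0.0023 M of side product, on the ground “Impurity has no clear effect on it.” Its sum of 0.00520 M is higher than this reckoning.
- The flask gives 0.00165 M of target and 0.00252 M of side product, a sum of 0.00417 M.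

    catalyst intermediate → free catalyst + target (k = 0.00440 s⁻¹)
    starting material + target → side product (k = 0.0490 M⁻¹ s⁻¹)
    free catalyst + impurity → spent catalyst (k = 73.0 M⁻¹ s⁻¹)
    starting material + free catalyst → catalyst intermediate (k = 0.540 M⁻¹ s⁻¹)

- Teal at its last reading, without the scatter, holds 0.00232 M of target and 0.00182 M of side product, while this flask, at nearly the same dose over a longer time, has less target and more side product. Read at 40 min, the same charge has a dose of 13.2 mM·min. Teal's yield per dose at 25.0 min turns that into 0.00201 M, and that neighbour holds 0.00200 M of [target] + [side product].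

(Readings and results were generated by integration with constants of no real substance, and the scatter is random.)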